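The flask holds less solid reagent than substrate, 0.0350 M against 0.050 M, so partner, which the solid reagent gives as it dissolves, is the limiting reagent, and its charge allows at most 70.0% product.

| flask | substrate | solid reagent | remark | time |
|---|---|---|---|---|
| north-east | 0.050 M (fed, over 4.0 min) | 0.023 M | run made earlier; the fed solution adds 1.0 times the starting volume |  |
| south | 0.050 M (fed, over 4.0 min) | 0.053 M | run made earlier; the fed solution adds 1.0 times the starting volume |  |
| south-east | 0.075 M (fed, over 4.0 min) | 0.035 M | run made earlier; the fed solution adds 1.0 times the starting volume |  |
| flask | 0.050 M (fed, over 4.0 min) | 0.0350 M | the fed solution adds 1.0 times the starting volume | 5.0 h |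

| run | time / h | substrate / % | product / % |
|---|---|---|---|
| north-east | 1.00 | 61.7 | 38.4 |
| north-east | 2.00 | 59.8 | 40.5 |
| north-east | 3.00 | 58.8 | 41.8 |
| north-east | 4.00 | 59.0 | 41.2 |
| south | 1.00 | 31.2 | 69.8 |
| south | 2.00 | 22.2 | 77.9 |
| south | 3.00 | 20.6 | 79.3 |
| south | 4.00 | 21.2 | 79.3 |
| south-east | 1.00 | 58.7 | 41.5 |
| south-east | 2.00 | 56.7 | 43.1 |
| south-east | 3.00 | 56.9 | 43.6 |
| south-east | 4.00 | 57.1 | 43.5 |

(readings scatter by 0.3 percentage points)

* which holds at 5.0 h: what has brought the reaction to rest, or that it has not come to rest (for what has run out or reacted, a solid counts together with what of it has only dissolved) (forward and back rates have come level / the partner has run out first / it is still moving / all of the substrate has reacted)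
* share of the substrate used up at 5.0 h
* product at 5.0 h, in percent of the substrate charged

- charges are per starting volume, the dose included; the dosed solution carries all of it
- given per volume of solution although it is solid: solid reagent
- the numbers in the tables scatter with a standard deviation of 0.3 percentage points
- what may be going on: substrate + partner <-> product; solid reagent <-> partner
- at the start none of the solid reagent is in solution
- the reaction counts as stopped when no species that holds the substrate changes by six tenths of a point or more over the second half of the time

I follow one substrate molecule at its fork: it stays substrate or becomes product. In the south run, product reads 79.3% at 3.00 h and 79.3% at 4.00 h, so that run stands at rest, with odds of product over substrate of 3.74. Its ledger: product holds 0.0397 M of partner, and the remainder, spread over 2.00 starting volumes, gives a free c(partner) of 0.00667 M. The odds divided by free c(partner) give the odds constant (the equilibrium constant), 560 M⁻¹. The north-east and south-east runs read 582 M⁻¹ and 642 M⁻¹, but their free partner is less than in the south run, so the scatter of 0.3 percentage points weighs more there, and I keep the south reading.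

Now the flask's books. The share that balances them is 59.5%. Product then holds 0.0297 M of the partner charged, and the rest gives a free c(partner) of 0.00262 M, whose odds of 1.47 match that share. This c(partner) is lower than in the south run, so I count the flask's solid as dissolved. The time of 5.0 h is longer than the 4.00 h of the south run, and partner and substrate both remain, so I expect forward and back rates level.

The forecast, a little above my figure, says forward and back rates have come level, with 60.2% (58.5% to 62%) used up and 60.2% (58.5% to 62%) as product: “The plateaus show a reversible equilibrium, not a reagent limit.”

The flask gives 59.8% used up and 59.8% as product at 5.0 h: forward and back rates have come level.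

    substrate + partner ⇌ product (K = 580 M⁻¹, k = 0.0350 M⁻¹ s⁻¹)
    solid reagent ⇌ partner, rate k2*(cs2 - [partner]) while solid is left; crystals form when [partner] > cs2 (solubility = 17.0 mM, k = 0.00330 s⁻¹)

At that time the flask holds 0.00256 M of partner, with product at 59.8% and substrate at 40.2%. For a neighbour charged with 0.085 M of substrate, the same books with the odds constant give 38.5%, and that neighbour flask stands at 38.6%.

(The data were generated by integration for substances that don't exist; noise was put on by code.)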